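**Retrosynthetic overview**

- Feature: the pyranone carbonyl carbon C4 sits on A-ring carbon C4a, and both ring neighbours of C4a carry oxygen (C5–OH and C8a–O1). C4 can therefore be the formyl carbon of the symmetric 2,6-dihydroxy-3,4,5-trimethoxybenzaldehyde 6, whose ortho-hydroxyl directs a metal into the aldehyde C–H bond.
- Key disconnection: C4–C3 and O1–C2 of the C ring, leading back to aldehyde 6 and the B-ring aroyl sulfoxonium ylide 11 (which carries C2 and C3). The pyranone is the only ring formed; the A and B rings come from benzenoid starting materials.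
- Aldehyde 6 comes from 3,4,5-trimethoxybenzoic acid (dibromination, Cu hydroxylation with decarboxylation, Vilsmeier formylation). Ylide 11 comes from methyl 2,4-dihydroxybenzoate (benzylation, acylation of dimethylsulfoxonium methylide).
- After ring closure: 5-O-benzylation, C3 oxygenation (dimethyldioxirane epoxidation, acid opening), 3-O-methylation, hydrogenolysis of the three benzyl ethers.

Key step: step 6

Remark: the target has no stereocentre, so the SMILES defines a single achiral compound and no stereocontrol is needed. The electron-rich polyphenols 3, 4 and 6 should be handled under inert gas.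

**Route**

Step 1
Reactants: 1 3,4,5-trimethoxybenzoic acid
Product: 2 2,6-dibromo-3,4,5-trimethoxybenzoic acid
Conditions: Br2 (2.5 equiv), AcOH, 60 °C
Reagents that add atoms: bromine, BrBr
Why: Electrophilic aromatic bromination; C2 and C6 are the only free ring positions and both are activated ortho/para by methoxy groups, so exhaustive bromination can only give the 2,6-dibromide.

Step 2
Reactants: 2 2,6-dibromo-3,4,5-trimethoxybenzoic acid
Product: 4 4,5,6-trimethoxybenzene-1,3-diol, via 2,6-dihydroxy-3,4,5-trimethoxybenzoic acid 3 (not isolated)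
Conditions: aq. NaOH, CuSO4·5H2O (cat.), reflux, N2; then aq. HCl to pH 1–2, 80 °C
Reagents that add atoms: sodium hydroxide, [Na+].[OH-]
Why: Ullmann-type copper-catalysed hydroxylation of ortho-bromobenzoates, assisted by carboxylate coordination to copper, followed by protodecarboxylation of the 2,6-dihydroxybenzoic acid through ipso-protonation of a ring carbon that is ortho to two hydroxyls and para to a methoxy group.

Step 3
Reactants: 4 4,5,6-trimethoxybenzene-1,3-diol
Product: 6 2,6-dihydroxy-3,4,5-trimethoxybenzaldehyde, via aryl iminium chloride 5 (not isolated)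
Conditions: POCl3, DMF, MeCN, 0 °C to rt; then H2O, 50 °C
Reagents that add atoms: N,N-dimethylformamide, CN(C)C=O; water, O
Why: Vilsmeier–Haack formylation at the only unsubstituted ring carbon, which lies between the two hydroxyls and is the most nucleophilic site, followed by hydrolysis of the iminium salt.

Step 4
Reactants: 7 methyl 2,4-dihydroxybenzoate
Product: 8 methyl 2,4-bis(benzyloxy)benzoate
Conditions: BnBr (2.5 equiv), K2CO3, DMF, 70 °C
Reagents that add atoms: benzyl bromide, BrCc1ccccc1
Why: Williamson ether synthesis; heating in DMF with excess reagent should also alkylate the hydrogen-bonded 2-hydroxyl.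

Step 5
Reactants: 8 methyl 2,4-bis(benzyloxy)benzoate; 9 trimethylsulfoxonium iodide
Product: 11 1-[2,4-bis(benzyloxy)phenyl]-2-[dimethyl(oxo)-λ6-sulfanylidene]ethan-1-one, via dimethylsulfoxonium methylide 10 (not isolated)
Conditions: 9 (3 equiv), KOtBu (3 equiv), THF, reflux; then 8, THF, reflux
Reagents that add atoms: none
Why: Acylation of the Corey–Chaykovsky methylide by the methyl ester; excess methylide deprotonates the β-keto sulfoxonium salt to the stabilised acyl ylide, which does not react further.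

Step 6
Reactants: 6 2,6-dihydroxy-3,4,5-trimethoxybenzaldehyde; 11 1-[2,4-bis(benzyloxy)phenyl]-2-[dimethyl(oxo)-λ6-sulfanylidene]ethan-1-one
Product: 13 2-[2,4-bis(benzyloxy)phenyl]-5-hydroxy-6,7,8-trimethoxy-4H-chromen-4-one, via 1,3-diketone 12 (not isolated)
Conditions: [Cp*RhCl2]2 (5 mol %), AgSbF6 (20 mol %), NaOAc (50 mol %), DCE, 80 °C, Ar; then TsOH·H2O (10 mol %), 80 °C
Reagents that add atoms: none
Why: The phenoxide of 6 binds cationic Cp*Rh(III) and directs cleavage of the formyl C–H bond to a five-membered acyl rhodacycle; the ylide coordinates through carbon, loses dimethyl sulfoxide to a rhodium carbene, and migratory insertion of the acyl group forms C4–C3, after which protonation releases diketone 12 and the catalyst. The closest known reaction is the Rh(III)-catalysed annulation of salicylaldehydes with aroyl sulfoxonium ylides to 2-arylchromones. The pyranone ring then closes by 6-exo-trig addition of an A-ring hydroxyl to the aroyl carbonyl and loss of water, forming O1–C2. No stereocentre is created. The selectivity needed is acylation of the carbene over decarbonylation and ring closure through the A-ring oxygen only; the chelating phenoxide holds the acyl–rhodium species for insertion, and both B-ring oxygens are benzylated, so only the A ring can close. Because 6 is symmetric, either hydroxyl may direct and the other becomes the 5-OH, and the redox-neutral conditions expose the electron-rich A ring to no oxidant.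

Step 7
Reactants: 13 2-[2,4-bis(benzyloxy)phenyl]-5-hydroxy-6,7,8-trimethoxy-4H-chromen-4-one
Product: 14 5-(benzyloxy)-2-[2,4-bis(benzyloxy)phenyl]-6,7,8-trimethoxy-4H-chromen-4-one
Conditions: BnBr, K2CO3, TBAI (cat.), DMF, 70 °C
Reagents that add atoms: benzyl bromide, BrCc1ccccc1
Why: Williamson benzylation of the chelated 5-hydroxyl under forcing conditions, which removes the free phenol before the oxidation step.

Step 8
Reactants: 14 5-(benzyloxy)-2-[2,4-bis(benzyloxy)phenyl]-6,7,8-trimethoxy-4H-chromen-4-one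
Product: 16 5-(benzyloxy)-2-[2,4-bis(benzyloxy)phenyl]-3-hydroxy-6,7,8-trimethoxy-4H-chromen-4-one, via flavone 2,3-epoxide 15 (not isolated)
Conditions: dimethyldioxirane (acetone solution, excess), CH2Cl2, 0 °C to rt; then TsOH·H2O (cat.), CH2Cl2, rt
Reagents that add atoms: dimethyldioxirane, CC1(C)OO1
Why: Dioxirane epoxidation of the C2=C3 enol-ether double bond, then acid opening of the epoxide at C2 (cation stabilised by O1 and the aryl group) and loss of H3, should give the flavonol.

Step 9
Reactants: 16 5-(benzyloxy)-2-[2,4-bis(benzyloxy)phenyl]-3-hydroxy-6,7,8-trimethoxy-4H-chromen-4-one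
Product: 17 5-(benzyloxy)-2-[2,4-bis(benzyloxy)phenyl]-3,6,7,8-tetramethoxy-4H-chromen-4-one
Conditions: MeI, K2CO3, acetone, reflux
Reagents that add atoms: iodomethane, CI
Why: Williamson O-methylation of the acidic 3-hydroxyl, the only free hydroxyl in the molecule.

Step 10
Reactants: 17 5-(benzyloxy)-2-[2,4-bis(benzyloxy)phenyl]-3,6,7,8-tetramethoxy-4H-chromen-4-one
Product: 18 2-(2,4-dihydroxyphenyl)-5-hydroxy-3,6,7,8-tetramethoxy-4H-chromen-4-one (5,2',4'-trihydroxy-3,6,7,8-tetramethoxyflavone)
Conditions: H2 (1 atm), 10% Pd/C, EtOAc–MeOH, rt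
Reagents that add atoms: none
Why: Catalytic hydrogenolysis of the three aryl benzyl ethers; the chromone C2=C3 bond and the methyl ethers should be inert at ambient pressure.

**Compound list**

1 | 3,4,5-trimethoxybenzoic acid | COc1cc(C(=O)O)cc(OC)c1OC | starting material
2 | 2,6-dibromo-3,4,5-trimethoxybenzoic acid | COc1c(Br)c(C(=O)O)c(Br)c(OC)c1OC | intermediate
3 | 2,6-dihydroxy-3,4,5-trimethoxybenzoic acid | COc1c(O)c(C(=O)O)c(O)c(OC)c1OC | intermediate (not isolated)
4 | 4,5,6-trimethoxybenzene-1,3-diol | COc1c(O)cc(O)c(OC)c1OC | intermediate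
5 | [(2,6-dihydroxy-3,4,5-trimethoxyphenyl)methylidene]dimethyliminium chloride | COc1c(O)c(C=[N+](C)C)c(O)c(OC)c1OC.[Cl-] | intermediate (not isolated)
6 | 2,6-dihydroxy-3,4,5-trimethoxybenzaldehyde | COc1c(O)c(C=O)c(O)c(OC)c1OC | intermediate
7 | methyl 2,4-dihydroxybenzoate | COC(=O)c1ccc(O)cc1O | starting material
8 | methyl 2,4-bis(benzyloxy)benzoate | COC(=O)c1ccc(OCc2ccccc2)cc1OCc1ccccc1 | intermediate
9 | trimethylsulfoxonium iodide | C[S+](C)(C)=O.[I-] | starting material
10 | dimethylsulfoxonium methylide | C[S+](C)(=O)[CH2-] | intermediate (not isolated)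
11 | 1-[2,4-bis(benzyloxy)phenyl]-2-[dimethyl(oxo)-λ6-sulfanylidene]ethan-1-one | CS(C)(=O)=CC(=O)c1ccc(OCc2ccccc2)cc1OCc1ccccc1 | intermediate
12 | 1-[2,4-bis(benzyloxy)phenyl]-3-(2,6-dihydroxy-3,4,5-trimethoxyphenyl)propane-1,3-dione | COc1c(O)c(C(=O)CC(=O)c2ccc(OCc3ccccc3)cc2OCc2ccccc2)c(O)c(OC)c1OC | intermediate (not isolated)
13 | 2-[2,4-bis(benzyloxy)phenyl]-5-hydroxy-6,7,8-trimethoxy-4H-chromen-4-one | COc1c(OC)c(O)c2c(=O)cc(-c3ccc(OCc4ccccc4)cc3OCc3ccccc3)oc2c1OC | intermediate
14 | 5-(benzyloxy)-2-[2,4-bis(benzyloxy)phenyl]-6,7,8-trimethoxy-4H-chromen-4-one | COc1c(OC)c(OCc2ccccc2)c2c(=O)cc(-c3ccc(OCc4ccccc4)cc3OCc3ccccc3)oc2c1OC | intermediate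
15 | 5-(benzyloxy)-2-[2,4-bis(benzyloxy)phenyl]-2,3-epoxy-6,7,8-trimethoxychroman-4-one (racemic) | COc1c(OC)c(OCc2ccccc2)c2C(=O)C3OC3(c4ccc(OCc5ccccc5)cc4OCc4ccccc4)Oc2c1OC | intermediate (not isolated)
16 | 5-(benzyloxy)-2-[2,4-bis(benzyloxy)phenyl]-3-hydroxy-6,7,8-trimethoxy-4H-chromen-4-one | COc1c(OC)c(OCc2ccccc2)c2c(=O)c(O)c(-c3ccc(OCc4ccccc4)cc3OCc3ccccc3)oc2c1OC | intermediate
17 | 5-(benzyloxy)-2-[2,4-bis(benzyloxy)phenyl]-3,6,7,8-tetramethoxy-4H-chromen-4-one | COc1c(OC)c(OCc2ccccc2)c2c(=O)c(OC)c(-c3ccc(OCc4ccccc4)cc3OCc3ccccc3)oc2c1OC | intermediate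
18 | 2-(2,4-dihydroxyphenyl)-5-hydroxy-3,6,7,8-tetramethoxy-4H-chromen-4-one | COc1c(OC)c(O)c2c(=O)c(OC)c(-c3ccc(O)cc3O)oc2c1OC | target

**Step count and risks**

Total steps: 10. Longest linear sequence: 8 steps (1, 2, 3, 6, 7, 8, 9, 10).

Steps most likely to fail:

1. Step 6 (key step). The two ortho-hydroxyls may hold rhodium as a bis-chelate and slow turnover. The acyl–rhodium species may lose CO before the carbene inserts. The ylide may be consumed by C–H activation of its own aryl ring. Cyclodehydration may stop at the diketone. Fallback, setting out from resorcinol 4 and ester 8: 4 is C-acetylated at its only free position (Ac2O, BF3·OEt2, 80 °C) to 1-(2,6-dihydroxy-3,4,5-trimethoxyphenyl)ethan-1-one F1. Ester 8 is saponified (LiOH, THF–H2O, then HCl) to 2,4-bis(benzyloxy)benzoic acid F2, which SOCl2 converts into 2,4-bis(benzyloxy)benzoyl chloride F3. F1 is deprotonated with excess LiHMDS in THF at −78 °C and C-acylated with F3, which should give the 1,3-diketone 12 after acidic work-up. Heating 12 with TsOH in toluene closes the pyranone, and the route resumes at 13.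

2. Step 2. The second C–O coupling at the hindered position may stay incomplete, bromine may be lost reductively, and the polyphenolate may be oxidised in hot alkali. Fallback, setting out from 2: silver-catalysed protodecarboxylation (Ag2CO3, AcOH, DMSO, 120 °C) should give 1,5-dibromo-2,3,4-trimethoxybenzene F4. Double Miyaura borylation (B2pin2, Pd(dppf)Cl2, KOAc, dioxane, 90 °C) gives 2,2'-(4,5,6-trimethoxy-1,3-phenylene)bis(4,4,5,5-tetramethyl-1,3,2-dioxaborolane) F5. Oxidation with aqueous H2O2 in buffered THF then gives the resorcinol, and the route resumes at 4.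

3. Step 8. Epoxidation of the electron-poor C2=C3 bond may be slow enough for the dioxirane to attack the benzylic C–H bonds of the benzyl ethers or the oxygen-rich A ring. Fallback, setting out from 14: deprotonation at C3 with LDA in THF at −78 °C gives 5-(benzyloxy)-2-[2,4-bis(benzyloxy)phenyl]-3-lithio-6,7,8-trimethoxy-4H-chromen-4-one F6. Trapping with B(OMe)3 gives dimethyl {5-(benzyloxy)-2-[2,4-bis(benzyloxy)phenyl]-6,7,8-trimethoxy-4-oxo-4H-chromen-3-yl}boronate F7. Oxidation with H2O2 and AcOH should give the flavonol, and the route resumes at 16.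

**Further compounds**

F1 | step 6 | 1-(2,6-dihydroxy-3,4,5-trimethoxyphenyl)ethan-1-one | COc1c(O)c(C(C)=O)c(O)c(OC)c1OC
F2 | step 6 | 2,4-bis(benzyloxy)benzoic acid | O=C(O)c1ccc(OCc2ccccc2)cc1OCc1ccccc1
F3 | step 6 | 2,4-bis(benzyloxy)benzoyl chloride | O=C(Cl)c1ccc(OCc2ccccc2)cc1OCc1ccccc1
F4 | step 2 | 1,5-dibromo-2,3,4-trimethoxybenzene | COc1c(Br)cc(Br)c(OC)c1OC
F5 | step 2 | 2,2'-(4,5,6-trimethoxy-1,3-phenylene)bis(4,4,5,5-tetramethyl-1,3,2-dioxaborolane) | COc1c(B2OC(C)(C)C(C)(C)O2)cc(B2OC(C)(C)C(C)(C)O2)c(OC)c1OC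
F6 | step 8 | 5-(benzyloxy)-2-[2,4-bis(benzyloxy)phenyl]-3-lithio-6,7,8-trimethoxy-4H-chromen-4-one | [Li]c1c(-c2ccc(OCc3ccccc3)cc2OCc2ccccc2)oc2c(OC)c(OC)c(OC)c(OCc3ccccc3)c2c1=O
F7 | step 8 | dimethyl {5-(benzyloxy)-2-[2,4-bis(benzyloxy)phenyl]-6,7,8-trimethoxy-4-oxo-4H-chromen-3-yl}boronate | COB(OC)c1c(-c2ccc(OCc3ccccc3)cc2OCc2ccccc2)oc2c(OC)c(OC)c(OC)c(OCc3ccccc3)c2c1=O
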